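(The runs are calculated with made-up constants, and the scatter is random.)

The closed, stirred flask holds a racemate of left-handed and right-handed substrate, a single-handed free catalyst and reagent, and each turnover spends one reagent.

| flask | left-handed substrate | right-handed substrate | reagent | free catalyst | precatalyst | added ligand | remark | time |
|---|---|---|---|---|---|---|---|---|
| south-west | 0.10 M | 0.10 M | 0.30 M | 0.50 mM | 25 µM | 0.79 mM | run made earlier |  |
| south-east | 0.10 M | 0.10 M | 0.30 M | 0.50 mM | 100 µM | 0.79 mM | run made earlier |  |
| flask | 0.10 M | 0.10 M | 0.300 M | 0.50 mM | 50 µM | 0.79 mM |  | 3.0 min |

| run | time / s | left-handed product / % | right-handed product / % |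
|---|---|---|---|
| south-west | 10.0 | 25.8 | 17.2 |
| south-west | 25.0 | 38.7 | 29.2 |
| south-west | 50.0 | 45.9 | 38.5 |
| south-west | 80.0 | 48.0 | 43.1 |
| south-west | 120 | 49.7 | 46.6 |
| south-east | 20.0 | 35.9 | 26.5 |
| south-east | 40.0 | 43.8 | 35.2 |
| south-east | 60.0 | 47.4 | 41.6 |
| south-east | 80.0 | 48.8 | 43.6 |
| south-east | 120 | 49.6 | 47.4 |

(each reading ± 0.5 percentage points)

- free catalyst is single-handed; left-handed substrate and right-handed substrate are mirror images of each other, charged as a racemate, each of them at the stated concentration
- steps that have been proposed: reagent + free catalyst + left-handed substrate -> free catalyst + left-handed product; reagent + free catalyst + right-handed substrate -> free catalyst + right-handed product; left-handed substrate + racemization catalyst <-> right-handed substrate + racemization catalyst; precatalyst -> racemization catalyst; racemization catalyst + added ligand <-> idle complex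
- an excess is the difference of the two amounts in percent of their sum
- an excess is below zero if the other one leads

1. left-handed product and right-handed product together, in percent of the left-handed substrate and right-handed substrate charged together, at 3.0 min
2. excess of left-handed product over right-handed product in the product at 3.0 min
3. whether the exchange between left-handed substrate and right-handed substrate keeps pace with the reaction: how far the product's excess at 3.0 min gets from its value without exchange to its value with instant exchange (above 80 % keeps pace, below 20 % hardly takes part, else lags behind)

The reagent charge over the two substrate charges together is 1.50; we call this the reagent cover. Above one the substrates are the limiting reagent, and full conversion leaves 33.3 % of the reagent charge. Both runs have the same cover. The two proposed steps to product are first order in reagent, so the reagent fraction is our clock.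

Over the first south-west reading, at 10.0 s, the reagent averaged 0.857 of its charge. So we read a right-handed decay of 0.0492 s⁻¹ at full charge, and 0.0164 s⁻¹ late on. At 120 s the readings put right-handed substrate, on average over the two runs, at 3.00 % of the two substrates charged. By our reckoning another 60.0 s takes that to 1.12 %. The same reading gives a selectivity factor of 1.72, which leaves 0.0725 % as left-handed substrate. Our reckoning is therefore 98.8 % converted, with an excess of 1.06 %.

The weak link is that this chain leaves exchange out. If exchange fed left-handed substrate to any weight, the late excess should rise with the precatalyst charge. Yet at 120 s the excess reads 3.22 % in the south-west run and 2.27 % in the south-east run, whose precatalyst charge is larger by a factor of 4.00. We see no rise in these readings, and the precatalyst charge of our flask lies between the two, so our numbers stand.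

The forecast gives 98.9 %, 1 % and "hardly takes part", a shade apart from our figures. Its ground: “the ligand largely shuts racemization down”.

The flask gives 98.9 %, 0.958 % and "hardly takes part", with 0.11 % of the way covered.

    reagent + free catalyst + left-handed substrate → free catalyst + left-handed product (k = 577 M⁻² s⁻¹)
    reagent + free catalyst + right-handed substrate → free catalyst + right-handed product (k = 339 M⁻² s⁻¹)
    left-handed substrate + racemization catalyst ⇌ right-handed substrate + racemization catalyst, rate k3*[racemization catalyst]*[left-handed substrate] forward; the back reaction follows from the equilibrium constant (k = 51.6 M⁻¹ s⁻¹)
    precatalyst → racemization catalyst (k = 0.0104 s⁻¹)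
    racemization catalyst + added ligand ⇌ idle complex, settled at all times (K = 92800 M⁻¹)

The largest single effect on conversion in this flask comes from the step to right-handed product: without it, conversion at 3.0 min is 50.1 % against 98.9 %. With a cover of 1.50, 34 % of the reagent charge still stands in this flask. The neighbour charged with 0.12 M of reagent has a cover of 0.600, below one, so its charge allows a conversion of 60.0 %. It gives 58.9 %, with 1.8 % of its reagent left and an excess of 16.3 %.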